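**Plan**
- Retrosynthesis: the CH2OH on pyrrole C5 is taken back to CHO. The C3–C4 bond of the 16-methylheptadecan-1-one chain is then cut homolytically, each carbon ending as a CO2H, which gives a γ-keto acid and 14-methylpentadecanoic acid. Last, the bond from the ring to the ketone carbon is cut to a formal 5-lithiopyrrole-2-carbaldehyde and succinic anhydride.
- Enabling feature: ketone C1 (on pyrrole C2) and chain C4 stand in a 1,4-relationship, so the head group is a succinoyl (4-oxobutanoic acid) unit whose decarboxylation leaves an unstabilised primary radical at C3. Both α-carbons of the pyrrole (C2 and C5) carry C=O groups, the C5 formyl standing in for CH2OH, which makes the ring electron-poor enough to survive an anode.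
- Forward order: the pyrrole ring is bought as pyrrole-2-carbaldehyde and masked as its aminal dimer. C5 is lithiated and succinoylated, an anodic decarboxylative cross-coupling joins the iso-C15 chain, and the aldehyde is reduced last.
- Stereochemistry: none arises; the target has no stereocentre and no stereogenic double bond.

Key step: step 3

Remark: the target SMILES holds no stereogenic element, so the compound is achiral and needs no stereocontrol; 14-methylpentadecanoic acid (isopalmitic acid) is taken as a catalogue iso-fatty acid.

**Route**

Step 1
Reactants: 1 1H-pyrrole-2-carbaldehyde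
Product: 2 5,10-bis(dimethylamino)-5H,10H-dipyrrolo[1,2-a:1′,2′-d]pyrazine (the 6-(dimethylamino)-1-azafulvene dimer; either relative configuration at the two aminal carbons serves, since both centres are cleared in step 2)
Conditions: Me2NH (40% aq., excess), rt; the dimer should crystallise and is filtered and dried
Reagents that add atoms: dimethylamine, CNC
Why: Condensation of the aldehyde with a secondary amine gives the 6-(dimethylamino)-1-azafulvene, which should dimerise head-to-tail by N–C aminal formation, masking N–H and CHO at once and placing an NMe2 group where it can direct lithiation to the free ring α-carbon.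

Step 2
Reactants: 2 5,10-bis(dimethylamino)-5H,10H-dipyrrolo[1,2-a:1′,2′-d]pyrazine; 3 succinic anhydride
Product: 6 4-(5-formyl-1H-pyrrol-2-yl)-4-oxobutanoic acid, via dilithiated aminal dimer 4 (not isolated), via dilithium bis(keto carboxylate) aminal 5 (not isolated)
Conditions: t-BuLi (2.2 equiv), THF, −15 °C; inverse addition to 3 (3 equiv), THF, −78 → 0 °C; aq. NaOAc, 60–70 °C; HCl to pH 2–3 (one mole of 2 delivers two moles of 6)
Reagents that add atoms: water, O
Why: Amine-directed α-lithiation of the aminal dimer gives a formal 5-lithiopyrrole-2-carbaldehyde that should open the cyclic anhydride by acyl substitution to the lithium γ-keto carboxylate (aryllithium acylation with a cyclic anhydride), the low temperature, inverse addition and carboxylate charge holding back a second addition, and mild aqueous hydrolysis of the aminal then returns N–H and CHO.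

Step 3
Reactants: 6 4-(5-formyl-1H-pyrrol-2-yl)-4-oxobutanoic acid; 7 14-methylpentadecanoic acid (3–4 equiv)
Product: 8 5-(16-methylheptadecanoyl)-1H-pyrrole-2-carbaldehyde
Conditions: undivided cell, smooth Pt anode and Pt cathode, MeOH, NaOMe (5–10 mol % of total acid), 40–45 °C, constant current ca. 0.2 A cm−2, periodic polarity reversal, stopped at ca. 1.3 F per mol of acid while the solution is still weakly acidic
Reagents that add atoms: none
Why: Mixed Kolbe electrolysis: both carboxylates are oxidised by one electron at the platinum anode, lose CO2, and the two primary radicals (13-methyltetradecyl from 7 and 3-oxo-3-(5-formylpyrrol-2-yl)propyl from 6) should combine in the anode layer to form the C3–C4 bond of the heptadecanone chain. The closest known reaction type is the crossed Kolbe coupling of a 4-oxoalkanoic acid with a fatty acid. No ring is closed and no stereocentre is created. Three selectivities are needed: radical over cation chemistry, secured because both radical carbons are primary and carry no α-heteroatom, aryl or carbonyl group (the ketone of 6 is β to the radical carbon), so Hofer–Moest over-oxidation is disfavoured; carboxylate oxidation over ring oxidation, secured by the carbonyl groups on both α-carbons (C2 and C5) of the pyrrole and by the weakly acidic medium that keeps N–H un-ionised; and cross- over homo-coupling, which is only statistical and is pushed toward 8 by the excess of 7, both homodimers differing widely in polarity from 8. A platinum cathode is used so that proton reduction to hydrogen outruns reduction of the two carbonyl groups.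

Step 4
Reactants: 8 5-(16-methylheptadecanoyl)-1H-pyrrole-2-carbaldehyde
Product: 9 1-[5-(hydroxymethyl)-1H-pyrrol-2-yl]-16-methylheptadecan-1-one
Conditions: NaBH4 (0.5 equiv), THF/MeOH 4:1, −10 → 0 °C; sat. aq. NH4Cl
Reagents that add atoms: none
Why: Chemoselective borohydride reduction: the unhindered formyl group is far more electrophilic than the alkyl pyrrol-2-yl ketone (a vinylogous amide flanked by a long chain), so a sub-stoichiometric charge of hydride at low temperature should stop at the primary alcohol, which the remaining 5-acyl group stabilises against azafulvene formation.

**Compound list**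

1 | 1H-pyrrole-2-carbaldehyde | O=Cc1ccc[nH]1 | starting material
2 | 5,10-bis(dimethylamino)-5H,10H-dipyrrolo[1,2-a:1′,2′-d]pyrazine (aminal centres temporary, configuration immaterial) | CN(C)C1c2cccn2C(N(C)C)c2cccn12 | intermediate
3 | succinic anhydride | O=C1CCC(=O)O1 | starting material
4 | dilithiated aminal dimer (Li on the ring carbon next to each ring nitrogen) | CN(C)C1c2ccc([Li])n2C(N(C)C)c2ccc([Li])n12 | intermediate
5 | dilithium bis(keto carboxylate) aminal | [Li+].[Li+].CN(C)C1c2ccc(C(=O)CCC(=O)[O-])n2C(N(C)C)c2ccc(C(=O)CCC(=O)[O-])n12 | intermediate
6 | 4-(5-formyl-1H-pyrrol-2-yl)-4-oxobutanoic acid | O=Cc1ccc(C(=O)CCC(=O)O)[nH]1 | intermediate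
7 | 14-methylpentadecanoic acid | CC(C)CCCCCCCCCCCCC(=O)O | starting material
8 | 5-(16-methylheptadecanoyl)-1H-pyrrole-2-carbaldehyde | CC(C)CCCCCCCCCCCCCCC(=O)c1ccc(C=O)[nH]1 | intermediate
9 | 1-[5-(hydroxymethyl)-1H-pyrrol-2-yl]-16-methylheptadecan-1-one | CC(C)CCCCCCCCCCCCCCC(=O)c1ccc(CO)[nH]1 | target

Total step count: 4
Longest linear sequence: 4 steps (1 → 2 → 6 → 8 → 9); 3 and 7 enter as bought.

**Steps most likely to fail**

Step 3. The pyrrole ring or the formyl C–H may be oxidised at the anode in competition with the carboxylates, filming the electrode, and part of the material is lost to statistical homocoupling. The fallback replaces anodic oxidation by a reductive decarboxylative coupling and sets out from 6 and 7. Each acid is esterified with N-hydroxyphthalimide (DIC, cat. DMAP, CH2Cl2), giving 1,3-dioxoisoindolin-2-yl 4-(5-formyl-1H-pyrrol-2-yl)-4-oxobutanoate F1 and 1,3-dioxoisoindolin-2-yl 14-methylpentadecanoate F2. The two redox-active esters are then joined by the known nickel-catalysed reductive doubly decarboxylative C(sp3)–C(sp3) cross-coupling (Ni(II)/terpyridine-type catalyst, cathodic reduction with a sacrificial Mg anode, NMP, F2 in excess). This should return to the route at 8.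

Step 2. The aryllithium may act as a base on the enolisable anhydride, or add a second time to the newly formed ketone. The fallback uses a chelation-controlled Weinreb ketone synthesis and sets out from 3 and 4. Anhydride 3 is opened with N,O-dimethylhydroxylamine (hydrochloride, Et3N, CH2Cl2) to 4-[methoxy(methyl)amino]-4-oxobutanoic acid F3, which is deprotonated with LiHMDS to lithium 4-[methoxy(methyl)amino]-4-oxobutanoate F4. Addition of the dilithiated dimer 4 at −78 °C should give the tetralithium tetrahedral bis-adduct F5, which cannot add a second time. Aqueous quench collapses it to 5, where the route is rejoined, and the hydrolysis of step 2 then gives 6.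

Step 4. The ketone may be reduced along with the aldehyde, or the new hydroxyl lost by over-reduction through an azafulvene. The fallback sets out from 8 and returns at 9. The stoichiometric hydride is replaced by an aldehyde-selective catalytic transfer hydrogenation (Cp*Ir(III) N-sulfonyl-1,2-diamine catalyst, HCO2Na, water/2-MeTHF, rt to 40 °C), whose metal hydride discriminates aldehydes from ketones by a wide margin. No new compound is made.

**Further compounds**

F1 | step 3 | 1,3-dioxoisoindolin-2-yl 4-(5-formyl-1H-pyrrol-2-yl)-4-oxobutanoate | O=Cc1ccc(C(=O)CCC(=O)ON2C(=O)c3ccccc3C2=O)[nH]1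
F2 | step 3 | 1,3-dioxoisoindolin-2-yl 14-methylpentadecanoate | CC(C)CCCCCCCCCCCCC(=O)ON1C(=O)c2ccccc2C1=O
F3 | step 2 | 4-[methoxy(methyl)amino]-4-oxobutanoic acid | CON(C)C(=O)CCC(=O)O
F4 | step 2 | lithium 4-[methoxy(methyl)amino]-4-oxobutanoate | [Li+].CON(C)C(=O)CCC(=O)[O-]
F5 | step 2 | tetralithium tetrahedral bis-adduct of 4 and F4 (not isolated; new centres temporary) | [Li+].[Li+].[Li+].[Li+].CN(C)C1c2ccc(C([O-])(CCC(=O)[O-])N(C)OC)n2C(N(C)C)c2ccc(C([O-])(CCC(=O)[O-])N(C)OC)n12
F0 | step 4 | none | none
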